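**Strategy**

The target is the 8,8''-dimer of acacetin. Everything rests on cutting the two C2–C1' bonds: in each ring C, C2 is the electron-poor terminus of the vinylogous ester O1–C2=C3–C4=O, and C1' belongs to an anisyl ring B. One double oxidative Heck arylation with 4-methoxyphenylboronic acid therefore sets both B rings onto bare C2–H positions of a symmetric 8,8'-bichromone. That precursor carries benzyl ethers on all four ring A oxygens, which one dibenzylation supplies and neutral hydrogenolysis removes, so no methyl ether ever has to be told from another. The crowded C8–C8' axis is made earlier by Ullmann coupling of an 8-iodochromone, where the phenol next to iodine is already tied up as O1.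

Key step: step 5

Assumption: the C8–C8'' axis carries four ortho substituents and is configurationally stable, but the target SMILES gives it no sense, so the route aims at the racemate.

Locant map: acetophenone C2–OH becomes C8a–O1, C3 becomes C8, C4–O becomes C7–O, and C6–O becomes C5–O of the chromone.

**Route**

Step 1
Reactants: 1 2',4',6'-trihydroxyacetophenone; 2 benzyl bromide
Product: 3 1-[2,4-bis(benzyloxy)-6-hydroxyphenyl]ethanone
Conditions: BnBr (2.1 equiv), K2CO3 (2.2 equiv), acetone, reflux
Reagents that add atoms: benzyl bromide, BrCc1ccccc1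
Why: Williamson ether synthesis in which the free 4-OH and one of the two equivalent chelated ortho OH groups are alkylated, while the last OH, locked in a hydrogen bond to the acetyl C=O, is too weak a nucleophile under K2CO3 to take a third benzyl group from the limited bromide.

Step 2
Reactants: 3 1-[2,4-bis(benzyloxy)-6-hydroxyphenyl]ethanone; 4 N-iodosuccinimide
Product: 5 1-[4,6-bis(benzyloxy)-2-hydroxy-3-iodophenyl]ethanone
Conditions: NIS (1.0 equiv), CF3CO2H (cat.), MeCN/CH2Cl2, 0 °C to rt, dark
Reagents that add atoms: N-iodosuccinimide, O=C1CCC(=O)N1I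
Why: Electrophilic aromatic iodination that should go to C3, the position ortho to the chelated phenol and para to the 6-benzyloxy group, because C5 is wedged between two benzyloxy groups, with one equivalent of 4 holding back a second iodination.

Step 3
Reactants: 5 1-[4,6-bis(benzyloxy)-2-hydroxy-3-iodophenyl]ethanone; 6 N,N-dimethylformamide dimethyl acetal
Product: 8 5,7-bis(benzyloxy)-8-iodo-4H-chromen-4-one, via enaminone 7 (not isolated)
Conditions: DMF dimethyl acetal (3 equiv), toluene, 100 °C; evaporate; conc. aq HCl, CH2Cl2, 40 °C
Reagents that add atoms: N,N-dimethylformamide dimethyl acetal, COC(OC)N(C)C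
Why: Standard enaminone route to 2,3-unsubstituted chromones, in which the acetyl CH3 condenses with the amide acetal and acid then triggers 6-endo-trig conjugate addition of the phenol oxygen to the enaminone beta carbon with loss of dimethylamine, conditions that the aryl iodide and the benzyl ethers tolerate.

Step 4
Reactants: 8 5,7-bis(benzyloxy)-8-iodo-4H-chromen-4-one (two molecules)
Product: 9 5,5',7,7'-tetrakis(benzyloxy)-8,8'-bichromone (racemic axis)
Conditions: activated Cu bronze (8 equiv), dry degassed NMP, 150 °C, Ar
Reagents that add atoms: none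
Why: Classical Ullmann reductive homocoupling through an arylcopper intermediate, well proven for 8-iodo-5,7-dialkoxyflavones with the same ortho environment; with the former phenol now bound as O1 no acidic proton can quench the arylcopper species, and NMP releases no secondary amine that could open the C2-unsubstituted pyranone.

Step 5
Reactants: 9 5,5',7,7'-tetrakis(benzyloxy)-8,8'-bichromone; 10 4-methoxyphenylboronic acid
Product: 12 5,5'',7,7''-tetra-O-benzyl derivative of the target, via monoarylated bichromone 11 (not isolated)
Conditions: 10 (5 equiv, in three portions), Pd(OCOCF3)2 (20 mol %), 1,10-phenanthroline (24 mol %), O2 (1 atm), dry DMF, 90 °C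
Reagents that add atoms: 4-methoxyphenylboronic acid, COc1ccc(B(O)O)cc1
Why: Transmetalation from 10 to the phenanthroline-bound divalent palladium trifluoroacetate gives a cationic 4-methoxyphenylpalladium species, which binds C2=C3 of one pyranone ring and inserts syn so that the aryl group lands on C2 and the metal on C3, alpha to C4=O. The C2–H is then anti to the metal, so the carbon-bound enolate slips through its oxygen-bound form to the other face, syn beta-hydride elimination rebuilds C2=C3, O2 returns the zerovalent palladium to divalent palladium, and the cycle repeats on the second, electronically independent half of 11. The closest known reaction is the oxidative (boron) Heck C2 arylation of simple chromones with arylboronic acids to flavones, used here twice on one molecule. No ring is closed and no stereocentre is formed; the C8–C8' axis is already in place, is not touched and stays racemic. The step needs C2 over C3 selectivity, which the polarisation of O1–C2=C3–C4=O secures, because the carbon ligand migrates to the electron-poor beta carbon and the metal ends up as the stabilised enolate. It also needs elimination to win over protonolysis of that enolate (which would stop at the flavanone level), which the dry aprotic medium, the O2 atmosphere and the absence of added acid favour, while the portionwise excess of 10 offsets its own oxidative losses.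

Step 6
Reactants: 12 5,5'',7,7''-tetra-O-benzyl derivative of the target
Product: 13 target (racemic)
Conditions: H2 (1 atm), 10% Pd/C, THF/MeOH, rt
Reagents that add atoms: none
Why: Catalytic hydrogenolysis cleaves only the four benzylic C–O bonds, since aryl methyl ethers are inert and the C2=C3 bond of a flavone is reduced far more slowly at one atmosphere, so stopping at the calculated hydrogen uptake should deliver 13 with both 4'-methoxy groups intact.

**Compound list**

1 | 2',4',6'-trihydroxyacetophenone | CC(=O)c1c(O)cc(O)cc1O | starting material
2 | benzyl bromide | BrCc1ccccc1 | starting material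
3 | 1-[2,4-bis(benzyloxy)-6-hydroxyphenyl]ethanone | CC(=O)c1c(O)cc(OCc2ccccc2)cc1OCc1ccccc1 | intermediate
4 | N-iodosuccinimide | O=C1CCC(=O)N1I | starting material
5 | 1-[4,6-bis(benzyloxy)-2-hydroxy-3-iodophenyl]ethanone | CC(=O)c1c(O)c(I)c(OCc2ccccc2)cc1OCc1ccccc1 | intermediate
6 | N,N-dimethylformamide dimethyl acetal | COC(OC)N(C)C | starting material
7 | (E)-1-[4,6-bis(benzyloxy)-2-hydroxy-3-iodophenyl]-3-(dimethylamino)prop-2-en-1-one | CN(C)/C=C/C(=O)c1c(O)c(I)c(OCc2ccccc2)cc1OCc1ccccc1 | intermediate
8 | 5,7-bis(benzyloxy)-8-iodo-4H-chromen-4-one | O=c1ccoc2c(I)c(OCc3ccccc3)cc(OCc3ccccc3)c12 | intermediate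
9 | 5,5',7,7'-tetrakis(benzyloxy)-8,8'-bichromone (8,8'-bi-4H-chromen-4-one, racemic axis) | O=c1ccoc2c(-c3c(OCc4ccccc4)cc(OCc4ccccc4)c4c(=O)ccoc34)c(OCc3ccccc3)cc(OCc3ccccc3)c12 | intermediate
10 | 4-methoxyphenylboronic acid | COc1ccc(B(O)O)cc1 | starting material
11 | 5,5',7,7'-tetrakis(benzyloxy)-2-(4-methoxyphenyl)-8,8'-bichromone (racemic axis) | COc1ccc(-c2cc(=O)c3c(OCc7ccccc7)cc(OCc7ccccc7)c(-c4c(OCc7ccccc7)cc(OCc7ccccc7)c5c(=O)ccoc45)c3o2)cc1 | intermediate
12 | 5,5',7,7'-tetrakis(benzyloxy)-2,2'-bis(4-methoxyphenyl)-8,8'-bichromone (racemic axis) | COc1ccc(-c2cc(=O)c3c(OCc7ccccc7)cc(OCc7ccccc7)c(-c4c(OCc7ccccc7)cc(OCc7ccccc7)c5c(=O)cc(-c6ccc(OC)cc6)oc45)c3o2)cc1 | intermediate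
13 | target (racemic axis) | COc1ccc(-c2cc(=O)c3c(O)cc(O)c(-c4c(O)cc(O)c5c(=O)cc(-c6ccc(OC)cc6)oc45)c3o2)cc1 | target

**Step count**

Total step count: 6
Longest linear sequence: 6 steps (1, 3, 5, 8, 9, 12, 13)

**Steps most likely to fail**

Step 5. The electron-rich 5,7-dioxygenated pyranones may insert too slowly. Oxidative homocoupling, oxidation and protodeboronation of the aryl donor could then outrun the arylation. The reaction could also stall after the first end, or protonolysis of the palladium enolate could divert material to the dihydro level.

The fallback builds the B rings by carbonyl chemistry and makes the axis last. It sets out from 5.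
- Claisen–Schmidt condensation with 4-methoxybenzaldehyde (KOH, EtOH, rt) should give (E)-1-[4,6-bis(benzyloxy)-2-hydroxy-3-iodophenyl]-3-(4-methoxyphenyl)prop-2-en-1-one F1.
- Oxidative cyclisation with catalytic I2 in DMSO at 120 °C should give 5,7-bis(benzyloxy)-8-iodo-2-(4-methoxyphenyl)-4H-chromen-4-one F2.
- Ullmann homocoupling of F2 (activated Cu bronze, NMP, 160 °C) comes back to the route at 12.

Step 4. Reductive loss of iodine through adventitious proton sources, sluggish coupling at a carbon flanked by two oxygen substituents, and thermal wear of the pyranone may erode the homocoupling.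

The fallback is a cross-coupling of two differentiated halves. It sets out from 8.
- Half of the material is converted by Miyaura borylation (B2pin2, PdCl2(dppf), KOAc, dioxane, 90 °C) into 5,7-bis(benzyloxy)-8-(4,4,5,5-tetramethyl-1,3,2-dioxaborolan-2-yl)-4H-chromen-4-one F3.
- F3 is joined to the other half of 8 by Suzuki–Miyaura coupling (Pd(OAc)2, SPhos, K3PO4, toluene/H2O, 100 °C), coming back to the route at 9.

Step 2. Poor site selectivity (attack at C5 instead of C3) or a second iodination may spoil the only regiochemical decision of the route.

The fallback closes ring C first and iodinates the chromone. It sets out from 3.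
- Condensation with 6 (toluene, 100 °C) should give (E)-1-[2,4-bis(benzyloxy)-6-hydroxyphenyl]-3-(dimethylamino)prop-2-en-1-one F4.
- HCl in CH2Cl2 closes F4 to 5,7-bis(benzyloxy)-4H-chromen-4-one F5.
- Iodination of F5 with 4 and catalytic CF3CO2H in MeCN comes back to the route at 8. It should go to C8, which is para to the 5-oxygen and ortho to the 7-oxygen and O1, whereas C6 is shielded by two benzyloxy groups. This is the usual outcome for 5,7-dialkoxyflavones.

**Further compounds**

F1 | step 5 | (E)-1-[4,6-bis(benzyloxy)-2-hydroxy-3-iodophenyl]-3-(4-methoxyphenyl)prop-2-en-1-one | COc1ccc(/C=C/C(=O)c2c(O)c(I)c(OCc3ccccc3)cc2OCc2ccccc2)cc1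
F2 | step 5 | 5,7-bis(benzyloxy)-8-iodo-2-(4-methoxyphenyl)-4H-chromen-4-one | COc1ccc(-c2cc(=O)c3c(OCc4ccccc4)cc(OCc4ccccc4)c(I)c3o2)cc1
F3 | step 4 | 5,7-bis(benzyloxy)-8-(4,4,5,5-tetramethyl-1,3,2-dioxaborolan-2-yl)-4H-chromen-4-one | CC1(C)OB(OC1(C)C)c1c(OCc2ccccc2)cc(OCc2ccccc2)c2c(=O)ccoc12
F4 | step 2 | (E)-1-[2,4-bis(benzyloxy)-6-hydroxyphenyl]-3-(dimethylamino)prop-2-en-1-one | CN(C)/C=C/C(=O)c1c(O)cc(OCc2ccccc2)cc1OCc1ccccc1
F5 | step 2 | 5,7-bis(benzyloxy)-4H-chromen-4-one | O=c1ccoc2cc(OCc3ccccc3)cc(OCc3ccccc3)c12
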